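**Retrosynthetic overview**
The strategy rests on the C1–C2 bond. C1 is the benzhydryl CH that carries the two identical 2,4,5-trimethoxyphenyl rings and is not stereogenic; C2 is the R-configured carbinol carbon bearing methyl C3 and is the only stereocentre.
C2–OH is traced back to C2–B(pin) (stereoretentive oxidation). C1–C2 is traced back to benzhydryl pinacol boronate 10 plus (S)-1-lithioethyl carbamate 13, joined by boronate formation and a 1,2-metallate shift under reagent control by (−)-sparteine.
The C1–aryl bond in 10 comes from an earlier, non-stereogenic lithiation–borylation between lithiated 2,4,5-trimethoxybenzyl carbamate 8 and aryl pinacol boronate 7.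
Carbamate 4 comes from the aldehyde 1, boronate 7 from the bromide 5, and ethyl carbamate 12 from ethanol.
No ring is formed; both benzene rings are bought with their methoxy groups in place.

Key step: step 6

Remark: C1 carries two identical aryl groups, so only C2 needs control; the target is R at C2, which corresponds to (−)-sparteine (taken as commercially available) in the lithiation. Cb = N,N-diisopropylcarbamoyl, pin = pinacolato.

**Route**

Step 1
Reactants: 1 2,4,5-trimethoxybenzaldehyde
Product: 2 (2,4,5-trimethoxyphenyl)methanol
Conditions: NaBH4, MeOH, 0 °C to rt; acid-free aqueous work-up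
Reagents that add atoms: none
Why: Sodium borohydride reduction of an aromatic aldehyde to the primary benzylic alcohol; the methoxy groups are inert and the acid-free work-up prevents ionisation of the electron-rich benzylic alcohol.

Step 2
Reactants: 2 (2,4,5-trimethoxyphenyl)methanol; 3 N,N-diisopropylcarbamoyl chloride
Product: 4 2,4,5-trimethoxybenzyl N,N-diisopropylcarbamate
Conditions: NaH, THF, 0 °C; then 3, 0 °C to 50 °C
Reagents that add atoms: N,N-diisopropylcarbamoyl chloride (3), CC(C)N(C(C)C)C(=O)Cl
Why: O-Carbamoylation of the sodium alkoxide by the carbamoyl chloride (nucleophilic acyl substitution), kept basic throughout so that the acid-labile 2,4,5-trimethoxybenzyl C–O bond never meets HCl.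

Step 3
Reactants: 5 1-bromo-2,4,5-trimethoxybenzene; 6 bis(pinacolato)diboron
Product: 7 4,4,5,5-tetramethyl-2-(2,4,5-trimethoxyphenyl)-1,3,2-dioxaborolane
Conditions: Pd(dppf)Cl2 (cat.), KOAc, 1,4-dioxane, 90 °C
Reagents that add atoms: bis(pinacolato)diboron (6), CC1(C)OB(OC1(C)C)B1OC(C)(C)C(C)(C)O1
Why: Miyaura borylation (oxidative addition into C–Br, acetate-assisted transmetalation with the diboron, reductive elimination); the weak base KOAc is chosen to suppress Suzuki homocoupling and protodeboronation of the electron-rich aryl boronate.

Step 4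
Reactants: 4 2,4,5-trimethoxybenzyl N,N-diisopropylcarbamate; 7 4,4,5,5-tetramethyl-2-(2,4,5-trimethoxyphenyl)-1,3,2-dioxaborolane
Product: 10 2-[bis(2,4,5-trimethoxyphenyl)methyl]-4,4,5,5-tetramethyl-1,3,2-dioxaborolane, via lithiated benzyl carbamate 8 (not isolated), via lithium boronate complex 9 (not isolated)
Conditions: s-BuLi, TMEDA, Et2O, −78 °C; then 7, −78 °C; then MgBr2, MeOH, −78 °C to rt
Reagents that add atoms: none
Why: Lithiation–borylation: s-BuLi/TMEDA removes a benzylic hydrogen α to the carbamate oxygen (carbamate-directed α-lithiation, expected to be faster at −78 °C than ring metalation), the organolithium adds to boron of 7, and the electron-rich aryl group then shifts from boron to the benzylic carbon with loss of carbamate (1,2-metallate rearrangement, promoted by MgBr2/MeOH), creating C1 with two identical aryl groups and therefore no stereocentre.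

Step 5
Reactants: 11 ethanol; 3 N,N-diisopropylcarbamoyl chloride
Product: 12 ethyl N,N-diisopropylcarbamate
Conditions: Et3N, EtOH (excess, as solvent), reflux; distillation
Reagents that add atoms: N,N-diisopropylcarbamoyl chloride (3), CC(C)N(C(C)C)C(=O)Cl
Why: Carbamoylation of ethanol by the carbamoyl chloride with triethylamine as HCl scavenger (nucleophilic acyl substitution), giving a distillable liquid carbamate.

Step 6
Reactants: 12 ethyl N,N-diisopropylcarbamate; 10 2-[bis(2,4,5-trimethoxyphenyl)methyl]-4,4,5,5-tetramethyl-1,3,2-dioxaborolane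
Product: 15 (R)-2-[1,1-bis(2,4,5-trimethoxyphenyl)propan-2-yl]-4,4,5,5-tetramethyl-1,3,2-dioxaborolane, via (S)-1-lithioethyl carbamate 13 (not isolated), via lithium boronate complex 14 (not isolated)
Conditions: s-BuLi, (−)-sparteine, Et2O, −78 °C, 5 h; then 10 (Et2O/toluene), −78 °C; then MgBr2·OEt2, −78 °C to reflux
Reagents that add atoms: none
Why: s-BuLi/(−)-sparteine removes the pro-S hydrogen of the OCH2 group of 12 to give the configurationally stable (S)-organolithium 13, which adds to the empty p orbital of boron in 10 with retention at carbon to give the tetracoordinate boronate 14; activation of the carbamate by MgBr2 and warming then move the benzhydryl group from boron to C2 anti-periplanar to the departing carbamate (1,2-metallate rearrangement), forming the C1–C2 bond. The closest known reaction type is the sparteine-mediated lithiation–borylation of primary O-alkyl N,N-diisopropylcarbamates with secondary and benzylic pinacol boronic esters. No ring is closed. C2 is the only new stereocentre and is under pure reagent control: (S)-13, retention on borylation and inversion in the 1,2-shift give (R)-15, and because C1 carries two identical aryl groups there is no diastereomer or matched/mismatched issue. The step needs attack at boron to win over removal of the dibenzylic B–C–H of 10, and C-migration to win over reversal or O-migration; the six electron-donating methoxy groups lower the acidity of that hydrogen, complex formation at −78 °C makes boron tetracoordinate before any warming, the non-stabilised alkyllithium adds irreversibly, and a secondary benzylic group should migrate readily once MgBr2 is added.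

Step 7
Reactants: 15 (R)-2-[1,1-bis(2,4,5-trimethoxyphenyl)propan-2-yl]-4,4,5,5-tetramethyl-1,3,2-dioxaborolane
Product: 16 (R)-1,1-bis(2,4,5-trimethoxyphenyl)propan-2-ol
Conditions: 30% H2O2, 2 M NaOH, THF, 0 °C to rt
Reagents that add atoms: hydrogen peroxide, OO
Why: Alkaline peroxide oxidation of the alkyl boronic ester: hydroperoxide adds to boron and C2 migrates from boron to oxygen with retention, so the R configuration set in step 6 is carried into the carbinol, and the basic medium spares the acid-sensitive electron-rich diarylmethyl unit.

**Compound list**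
1 | 2,4,5-trimethoxybenzaldehyde | COc1cc(OC)c(C=O)cc1OC | starting material
2 | (2,4,5-trimethoxyphenyl)methanol | COc1cc(OC)c(CO)cc1OC | intermediate
3 | N,N-diisopropylcarbamoyl chloride | CC(C)N(C(C)C)C(=O)Cl | starting material
4 | 2,4,5-trimethoxybenzyl N,N-diisopropylcarbamate | COc1cc(OC)c(COC(=O)N(C(C)C)C(C)C)cc1OC | intermediate
5 | 1-bromo-2,4,5-trimethoxybenzene | COc1cc(OC)c(Br)cc1OC | starting material
6 | bis(pinacolato)diboron | CC1(C)OB(OC1(C)C)B1OC(C)(C)C(C)(C)O1 | starting material
7 | 4,4,5,5-tetramethyl-2-(2,4,5-trimethoxyphenyl)-1,3,2-dioxaborolane | COc1cc(OC)c(B2OC(C)(C)C(C)(C)O2)cc1OC | intermediate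
8 | lithio(2,4,5-trimethoxyphenyl)methyl N,N-diisopropylcarbamate (racemic, TMEDA-solvated, not isolated) | COc1cc(OC)c(C([Li])OC(=O)N(C(C)C)C(C)C)cc1OC | intermediate
9 | lithium [(N,N-diisopropylcarbamoyloxy)(2,4,5-trimethoxyphenyl)methyl](2,4,5-trimethoxyphenyl)(pinacolato)borate (racemic, not isolated) | [Li+].COc1cc(OC)c(C(OC(=O)N(C(C)C)C(C)C)[B-]2(OC(C)(C)C(C)(C)O2)c2cc(OC)c(OC)cc2OC)cc1OC | intermediate
10 | 2-[bis(2,4,5-trimethoxyphenyl)methyl]-4,4,5,5-tetramethyl-1,3,2-dioxaborolane | COc1cc(OC)c(C(B2OC(C)(C)C(C)(C)O2)c2cc(OC)c(OC)cc2OC)cc1OC | intermediate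
11 | ethanol | CCO | starting material
12 | ethyl N,N-diisopropylcarbamate | CCOC(=O)N(C(C)C)C(C)C | intermediate
13 | (S)-1-lithioethyl N,N-diisopropylcarbamate, (−)-sparteine complex (not isolated) | C[C@H]([Li])OC(=O)N(C(C)C)C(C)C | intermediate
14 | lithium [bis(2,4,5-trimethoxyphenyl)methyl][(1S)-1-(N,N-diisopropylcarbamoyloxy)ethyl](pinacolato)borate (not isolated) | [Li+].C[C@H]([B-]1(OC(C)(C)C(C)(C)O1)C(c1cc(OC)c(OC)cc1OC)c1cc(OC)c(OC)cc1OC)OC(=O)N(C(C)C)C(C)C | intermediate
15 | (R)-2-[1,1-bis(2,4,5-trimethoxyphenyl)propan-2-yl]-4,4,5,5-tetramethyl-1,3,2-dioxaborolane | COc1cc(OC)c(C(c2cc(OC)c(OC)cc2OC)[C@@H](C)B2OC(C)(C)C(C)(C)O2)cc1OC | intermediate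
16 | (R)-1,1-bis(2,4,5-trimethoxyphenyl)propan-2-ol | COc1cc(OC)c(C(c2cc(OC)c(OC)cc2OC)[C@@H](C)O)cc1OC | target

**Totals**
Total step count: 7. Longest linear sequence: 5 steps (1 → 2 → 4 → 6 → 7).

**Steps most likely to fail**

Step 6 (key step). What may go wrong: slow or incomplete capture of the bulky sparteine-bound carbanion by the hindered, doubly ortho-substituted benzhydryl boronate; competing removal of the acidic B–C–H; or a sluggish 1,2-shift with the poor carbamate leaving group. The fallback replaces the carbenoid by a diamine-free one with a better leaving group, made by tin–lithium exchange. It sets out from 10 and returns at 15. 2,4,6-Triisopropylbenzoic acid would be O-ethylated with bromoethane (K2CO3, DMF) to ethyl 2,4,6-triisopropylbenzoate F1. Treatment with s-BuLi/(−)-sparteine in Et2O at −78 °C should give (S)-1-lithioethyl 2,4,6-triisopropylbenzoate F2, which is trapped with Me3SnCl with retention to give (S)-1-(trimethylstannyl)ethyl 2,4,6-triisopropylbenzoate F3; this can be purified and enriched before use. n-BuLi at −78 °C would regenerate F2 free of diamine. Addition of 10 should then give the lithium boronate complex F4, in which the benzoate leaves on warming to rt and the benzhydryl group migrates with inversion to deliver 15.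

Step 4. What may go wrong: competing ring metalation of the electron-rich arene, or reversible boronate-complex formation with the ortho-substituted aryl boronate, leaving low conversion to the benzhydryl boronate. The fallback builds the C1–aryl bond by carbonyl addition and installs boron by catalytic C–O borylation. It sets out from 5 and 1 and returns at 10. Magnesium insertion into 5 (THF) would give (2,4,5-trimethoxyphenyl)magnesium bromide F5, which adds to 1 to give bis(2,4,5-trimethoxyphenyl)methanol F6. Copper-catalysed deoxygenative borylation of this benzylic alcohol with 6 (Cu/Xantphos catalyst, Ti(OiPr)4, toluene, heat) would then give 10.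

Step 3. What may go wrong: slow oxidative addition of palladium into the electron-rich, ortho-substituted C–Br bond, with protodeboronation or homocoupling taking over. The fallback uses an organolithium–borate sequence in place of catalysis. It sets out from 5 and returns at 7. Bromine–lithium exchange with n-BuLi (THF, −78 °C) would give (2,4,5-trimethoxyphenyl)lithium F7, which is trapped with 2-isopropoxy-4,4,5,5-tetramethyl-1,3,2-dioxaborolane to give the lithium aryl(isopropoxy)(pinacolato)borate F8; aqueous work-up releases isopropoxide and gives 7.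

**Further compounds**
F1 | step 6 | ethyl 2,4,6-triisopropylbenzoate | CCOC(=O)c1c(C(C)C)cc(C(C)C)cc1C(C)C
F2 | step 6 | (S)-1-lithioethyl 2,4,6-triisopropylbenzoate | C[C@H]([Li])OC(=O)c1c(C(C)C)cc(C(C)C)cc1C(C)C
F3 | step 6 | (S)-1-(trimethylstannyl)ethyl 2,4,6-triisopropylbenzoate | C[C@H]([Sn](C)(C)C)OC(=O)c1c(C(C)C)cc(C(C)C)cc1C(C)C
F4 | step 6 | lithium [bis(2,4,5-trimethoxyphenyl)methyl][(1S)-1-(2,4,6-triisopropylbenzoyloxy)ethyl](pinacolato)borate | [Li+].C[C@H]([B-]1(OC(C)(C)C(C)(C)O1)C(c1cc(OC)c(OC)cc1OC)c1cc(OC)c(OC)cc1OC)OC(=O)c1c(C(C)C)cc(C(C)C)cc1C(C)C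
F5 | step 4 | (2,4,5-trimethoxyphenyl)magnesium bromide | COc1cc(OC)c([Mg]Br)cc1OC
F6 | step 4 | bis(2,4,5-trimethoxyphenyl)methanol | COc1cc(OC)c(C(O)c2cc(OC)c(OC)cc2OC)cc1OC
F7 | step 3 | (2,4,5-trimethoxyphenyl)lithium | COc1cc(OC)c([Li])cc1OC
F8 | step 3 | lithium isopropoxy(pinacolato)(2,4,5-trimethoxyphenyl)borate | [Li+].COc1cc(OC)c([B-]2(OC(C)C)OC(C)(C)C(C)(C)O2)cc1OC
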